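**Strategy.** The α-methylene-γ-lactone (ring O1–C12–C11–C7–C6, germacranolide numbering) is cut at C11–C12 and O1–C6. This leaves CO2, which brings C12 and both lactone oxygens, and a C11–C7–C6 unit that is nucleophilic at C11 (2-bromoalkene) and electrophilic at C6 (C5–C6 epoxide). In one operation nickel-catalysed reductive carboxylation makes the C11 acrylate, and its carboxyl group opens the epoxide 5-exo at C6 with inversion; this sets C6 and frees the C5 hydroxyl. The precursor is an acyclic furanone bromo-epoxide built from 2-C-methyl-D-erythronolactone (C1, C8–C10), isopropenylacetylene and an enynyl boronate. Ring-closing metathesis at C4=C5 closes the ten-membered ring last.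

Key step: step 10

Remark: positions are numbered as in germacranolides (C1 ketone, C2=C3 furanone enol ether, C4=C5, C6 lactone CH–O, C7, C8 ester carbinol, C9 carbinol, C10 quaternary carbon, C11/C12/C13 lactone α-carbon/carbonyl/methylene, O1 lactone ring oxygen); compounds 1, 3 and 7 are taken to be catalogue compounds.

**Step 1**
Reactants: 1 2-C-methyl-D-erythrono-1,4-lactone
Product: 2 C9-O-TBS lactone, (3R,4R)-4-[(tert-butyldimethylsilyl)oxy]-3-hydroxy-3-methyloxolan-2-one
Conditions: TBSCl, imidazole, DMF, 25 °C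
Reagents that add atoms: tert-butyldimethylsilyl chloride, C[Si](C)(Cl)C(C)(C)C
Why: Silyl ether formation discriminates sterically between the secondary hydroxyl (the later C9–OH) and the tertiary hydroxyl (the later C10–OH), so only the secondary one should be protected.

**Step 2**
Reactants: 2 C9-O-TBS lactone; 3 2-methylbut-1-en-3-yne
Product: 5 furanone alcohol (5-isopropenyl-2-methyl-3(2H)-furanone carrying the CH(OTBS)CH2OH chain at C10), via alkynyl lactol 4 (not isolated)
Conditions: 3 (2.5 equiv), n-BuLi (2.4 equiv), THF, −78 °C; AcOH quench at −78 °C; crude with Ph3PAuCl (5 mol %), AgOTf (5 mol %), toluene, 25 °C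
Reagents that add atoms: none
Why: The lithium acetylide should add once to the lactone carbonyl (stable tetrahedral hemiketalate), and the lactol/α'-hydroxy ynone then undergoes gold-catalysed 5-endo-dig cycloisomerisation through the free tertiary C10 hydroxyl to the 3(2H)-furanone, with C9 and C10 carried over unchanged from the sugar lactone.

**Step 3**
Reactants: 5 furanone alcohol
Product: 6 furanone aldehyde (C8 aldehyde, α-OTBS at C9)
Conditions: Dess–Martin periodinane, NaHCO3, CH2Cl2, 0 → 25 °C
Reagents that add atoms: none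
Why: Dess–Martin oxidation of the primary alcohol under buffered conditions should give the α-silyloxy aldehyde without epimerisation at C9.

**Step 4**
Reactants: 7 (E)-pent-2-en-4-yn-1-ol
Product: 8 (E)-pent-2-en-4-yn-1-yl acetate
Conditions: Ac2O, pyridine, DMAP (cat.), CH2Cl2, 0 °C
Reagents that add atoms: acetic anhydride, CC(=O)OC(C)=O
Why: Routine O-acetylation turns the allylic alcohol into a leaving group for π-allyl formation.

**Step 5**
Reactants: 8 (E)-pent-2-en-4-yn-1-yl acetate
Product: 9 (E)-4,4,5,5-tetramethyl-2-(pent-2-en-4-yn-1-yl)-1,3,2-dioxaborolane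
Conditions: B2pin2, Pd(dba)2 (5 mol %), DMSO, 50 °C
Reagents that add atoms: bis(pinacolato)diboron, CC1(C)OB(OC1(C)C)B1OC(C)(C)C(C)(C)O1
Why: Miyaura-type borylation of the allylic acetate via a π-allyl palladium acetate should place boron at the unsubstituted terminus and give the linear (E)-allylboronate.

**Step 6**
Reactants: 6 furanone aldehyde; 9 (E)-enynyl pinacol boronate
Product: 10 homoallylic alcohol (C8–OH; C7 bearing ethynyl and vinyl; 7,8-anti and 8,9-syn)
Conditions: 9 (1.5 equiv), (S)-TRIP [(S)-3,3'-bis(2,4,6-triisopropylphenyl)-1,1'-binaphthyl-2,2'-diyl hydrogen phosphate] (10 mol %), 4 Å MS, toluene, −30 °C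
Reagents that add atoms: none
Why: Chiral phosphoric acid-catalysed allylboration through a closed chair transition state: the (E)-γ-alkynyl boronate gives the 7,8-anti relation, and the (S)-catalyst is chosen to direct the boronate to the aldehyde face that gives 8S against the weak Felkin–Anh bias of the α-silyloxy aldehyde, so C7 and C8 are set together.

**Step 7**
Reactants: 10 homoallylic alcohol
Product: 11 bromoalkene alcohol (C7 bearing 1-bromoethenyl and vinyl)
Conditions: B-bromo-9-BBN (2.2 equiv), CH2Cl2, 0 °C; AcOH, 0 °C; aq. NaHCO3 work-up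
Reagents that add atoms: B-bromo-9-borabicyclo[3.3.1]nonane, BrB1C2CCCC1CCC2
Why: Bromoboration adds B–Br syn across the terminal alkyne only (Br to the internal carbon C11) and protonolysis of the alkenyl–boron bond with acetic acid gives the 2-bromo-1-alkene, while alkenes do not react and the C8 hydroxyl, borylated by the second equivalent, is released on work-up.

**Step 8**
Reactants: 11 bromoalkene alcohol
Product: 12 epoxy alcohol (C5–C6 epoxide, epoxide oxygen 1,3-syn to C8–OH)
Conditions: VO(acac)2 (10 mol %), t-BuOOH (decane), CH2Cl2, 25 °C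
Reagents that add atoms: tert-butyl hydroperoxide, CC(C)(C)OO
Why: Hydroxyl-directed vanadium-catalysed epoxidation of the homoallylic alcohol through a chair-like vanadate ester, with the C9 and C11 substituents equatorial, should deliver oxygen to the C5=C6 vinyl group syn to C8–OH, while the bromoalkene is inductively deactivated and the dienone alkenes are electron-poor and remote.

**Step 9**
Reactants: 12 epoxy alcohol
Product: 13 epoxy isobutyrate (C8–O–C(=O)CH(CH3)2)
Conditions: (i-PrCO)2O, Et3N, DMAP, CH2Cl2, 25 °C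
Reagents that add atoms: isobutyric anhydride, CC(C)C(=O)OC(=O)C(C)C
Why: DMAP-catalysed acylation of the hindered secondary C8 alcohol installs the isobutyrate of the target and removes a hydroxyl that could otherwise compete for the carboxyl group in step 10.

**Step 10**
Reactants: 13 epoxy isobutyrate
Product: 15 hydroxymethyl lactone (trans-fused α-methylene-γ-lactone with CH2OH at C6), via epoxy acid 14 (not isolated)
Conditions: NiBr2(2,2'-bipyridine) (10 mol %), Mn powder (3 equiv), CO2 (1 atm), DMA, 25 °C; then aq. citric acid; CSA (cat.), CH2Cl2, 25 °C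
Reagents that add atoms: carbon dioxide, O=C=O
Why: Oxidative addition of the C11–Br bond to zerovalent nickel, one-electron reduction by manganese and insertion of CO2 into the alkenyl–nickel bond form C11–C12 as a manganese 2-alkylacrylate, and on acidification the free acid 14 attacks C6 of the neighbouring C5–C6 epoxide from the back side and forms O1–C6. The closest known reaction types are the nickel-catalysed reductive carboxylation of alkenyl and aryl halides or triflates with CO2 and manganese, and the spontaneous lactonisation of γ,δ-epoxy acids. The lactone ring (O1, C12, C11, C7, C6) closes 5-exo-tet, whereas 6-endo attack at C5 would need a δ-lactone and a poorer trajectory. The only new stereocentre, C6, is set by SN2 inversion of the epoxide carbon whose configuration was fixed in step 8, which places the C5 carbon trans to the C8 side chain on the lactone. The step needs chemoselective activation of the bromoalkene in the presence of the epoxide, the dienone and the ester; this rests on the fast oxidative addition of the 2-bromoalkene, the absence of iodide and strong Lewis acids, and the 1,3 placement of C11 and C6 across C7. Both lactone oxygens and C12 thus come from one molecule of CO2.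

**Step 11**
Reactants: 15 hydroxymethyl lactone
Product: 16 lactone aldehyde (C5 aldehyde)
Conditions: Dess–Martin periodinane, NaHCO3, CH2Cl2, 0 °C
Reagents that add atoms: none
Why: Buffered Dess–Martin oxidation of the primary C5 alcohol should give the aldehyde without epimerisation at C6 and without touching the Michael acceptors.

**Step 12**
Reactants: 16 lactone aldehyde
Product: 17 vinyl lactone (C6–CH=CH2; diene for ring closure)
Conditions: Ph3PCH3Br, KN(SiMe3)2, THF, −78 → 0 °C
Reagents that add atoms: methyltriphenylphosphonium bromide, C[P+](c1ccccc1)(c1ccccc1)c1ccccc1.[Br-]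
Why: Wittig methylenation with the non-stabilised ylide at low temperature should be faster at the aldehyde than at the hindered vinylogous-ester ketone, the esters or the acrylate, and turns C5 into the terminal alkene needed for ring closure.

**Step 13**
Reactants: 17 vinyl lactone
Product: 18 O9-TBS ether of the target (ten-membered ring closed, 4Z)
Conditions: second-generation Hoveyda–Grubbs catalyst (20 mol %), 1,4-benzoquinone (40 mol %), toluene (1 mM), 100 °C
Reagents that add atoms: none
Why: Ring-closing metathesis between the C6 vinyl group and the isopropenyl group on the furanone releases ethene and forms the trisubstituted C4=C5 alkene, whose Z geometry is enforced by the bridged ten-membered ring.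

**Step 14**
Reactants: 18 O9-TBS ether of the target
Product: 19 CNP0265772.1 (target)
Conditions: HF·pyridine, pyridine, THF, 0 → 25 °C
Reagents that add atoms: none
Why: Buffered HF·pyridine cleaves the silyl ether under weakly acidic conditions that should not cause acyl migration from O8 to O9 or attack the Michael acceptors.

**Compound list**

1 | 2-C-methyl-D-erythrono-1,4-lactone, (3R,4R)-3,4-dihydroxy-3-methyloxolan-2-one | O=C1[C@](C)(O)[C@H](O)CO1 | starting material
2 | (3R,4R)-4-[(tert-butyldimethylsilyl)oxy]-3-hydroxy-3-methyloxolan-2-one | O=C1[C@](C)(O)[C@H](O[Si](C)(C)C(C)(C)C)CO1 | intermediate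
3 | 2-methylbut-1-en-3-yne | C=C(C)C#C | starting material
4 | (3R,4R)-4-[(tert-butyldimethylsilyl)oxy]-3-methyl-2-(3-methylbut-3-en-1-yn-1-yl)oxolane-2,3-diol (mixture at the hemiketal carbon) | C=C(C)C#CC1(O)[C@](C)(O)[C@H](O[Si](C)(C)C(C)(C)C)CO1 | intermediate
5 | (2R)-2-[(1R)-1-[(tert-butyldimethylsilyl)oxy]-2-hydroxyethyl]-2-methyl-5-(prop-1-en-2-yl)furan-3(2H)-one | C=C(C)C1=CC(=O)[C@](C)(O1)[C@H](O[Si](C)(C)C(C)(C)C)CO | intermediate
6 | (2S)-2-[(tert-butyldimethylsilyl)oxy]-2-[(2R)-2-methyl-3-oxo-5-(prop-1-en-2-yl)-2,3-dihydrofuran-2-yl]acetaldehyde | C=C(C)C1=CC(=O)[C@](C)(O1)[C@H](O[Si](C)(C)C(C)(C)C)C=O | intermediate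
7 | (E)-pent-2-en-4-yn-1-ol | C#C/C=C/CO | starting material
8 | (E)-pent-2-en-4-yn-1-yl acetate | C#C/C=C/COC(C)=O | intermediate
9 | (E)-4,4,5,5-tetramethyl-2-(pent-2-en-4-yn-1-yl)-1,3,2-dioxaborolane | C#C/C=C/CB1OC(C)(C)C(C)(C)O1 | intermediate
10 | (2R)-2-[(1R,2S,3R)-1-[(tert-butyldimethylsilyl)oxy]-3-ethynyl-2-hydroxypent-4-en-1-yl]-2-methyl-5-(prop-1-en-2-yl)furan-3(2H)-one | C=C(C)C1=CC(=O)[C@](C)(O1)[C@H](O[Si](C)(C)C(C)(C)C)[C@@H](O)[C@@H](C#C)C=C | intermediate
11 | (2R)-2-[(1R,2S,3S)-3-(1-bromoethenyl)-1-[(tert-butyldimethylsilyl)oxy]-2-hydroxypent-4-en-1-yl]-2-methyl-5-(prop-1-en-2-yl)furan-3(2H)-one | C=C(C)C1=CC(=O)[C@](C)(O1)[C@H](O[Si](C)(C)C(C)(C)C)[C@@H](O)[C@@H](C(Br)=C)C=C | intermediate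
12 | (2R)-2-[(1R,2S,3R)-4-bromo-1-[(tert-butyldimethylsilyl)oxy]-2-hydroxy-3-[(2R)-oxiran-2-yl]pent-4-en-1-yl]-2-methyl-5-(prop-1-en-2-yl)furan-3(2H)-one | C=C(C)C1=CC(=O)[C@](C)(O1)[C@H](O[Si](C)(C)C(C)(C)C)[C@@H](O)[C@@H](C(Br)=C)[C@@H]1CO1 | intermediate
13 | (1R,2S,3S)-4-bromo-1-[(tert-butyldimethylsilyl)oxy]-1-[(2R)-2-methyl-3-oxo-5-(prop-1-en-2-yl)-2,3-dihydrofuran-2-yl]-3-[(2R)-oxiran-2-yl]pent-4-en-2-yl 2-methylpropanoate | C=C(C)C1=CC(=O)[C@](C)(O1)[C@H](O[Si](C)(C)C(C)(C)C)[C@@H](OC(=O)C(C)C)[C@@H](C(Br)=C)[C@@H]1CO1 | intermediate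
14 | (3S,4S,5R)-5-[(tert-butyldimethylsilyl)oxy]-2-methylidene-5-[(2R)-2-methyl-3-oxo-5-(prop-1-en-2-yl)-2,3-dihydrofuran-2-yl]-4-[(2-methylpropanoyl)oxy]-3-[(2R)-oxiran-2-yl]pentanoic acid | C=C(C)C1=CC(=O)[C@](C)(O1)[C@H](O[Si](C)(C)C(C)(C)C)[C@@H](OC(=O)C(C)C)[C@@H](C(=C)C(=O)O)[C@@H]1CO1 | intermediate
15 | (1S,2R)-2-[(tert-butyldimethylsilyl)oxy]-1-[(2S,3S)-2-(hydroxymethyl)-4-methylidene-5-oxooxolan-3-yl]-2-[(2R)-2-methyl-3-oxo-5-(prop-1-en-2-yl)-2,3-dihydrofuran-2-yl]ethyl 2-methylpropanoate | C=C(C)C1=CC(=O)[C@](C)(O1)[C@H](O[Si](C)(C)C(C)(C)C)[C@@H](OC(=O)C(C)C)[C@@H]2[C@@H](CO)OC(=O)C2=C | intermediate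
16 | (1S,2R)-2-[(tert-butyldimethylsilyl)oxy]-1-[(2S,3R)-2-formyl-4-methylidene-5-oxooxolan-3-yl]-2-[(2R)-2-methyl-3-oxo-5-(prop-1-en-2-yl)-2,3-dihydrofuran-2-yl]ethyl 2-methylpropanoate | C=C(C)C1=CC(=O)[C@](C)(O1)[C@H](O[Si](C)(C)C(C)(C)C)[C@@H](OC(=O)C(C)C)[C@@H]2[C@@H](C=O)OC(=O)C2=C | intermediate
17 | (1S,2R)-2-[(tert-butyldimethylsilyl)oxy]-1-[(2R,3S)-2-ethenyl-4-methylidene-5-oxooxolan-3-yl]-2-[(2R)-2-methyl-3-oxo-5-(prop-1-en-2-yl)-2,3-dihydrofuran-2-yl]ethyl 2-methylpropanoate | C=C(C)C1=CC(=O)[C@](C)(O1)[C@H](O[Si](C)(C)C(C)(C)C)[C@@H](OC(=O)C(C)C)[C@@H]2[C@@H](C=C)OC(=O)C2=C | intermediate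
18 | 9-O-TBS ether of the target: (4Z,6R,7S,8S,9R,10R)-9-[(tert-butyldimethylsilyl)oxy]-8-(2-methylpropanoyloxy)-3,10-epoxy-1-oxogermacra-2,4,11(13)-trien-12,6-olide | C=C1C(=O)O[C@@H]2/C=C(/C)C3=CC(=O)[C@](C)(O3)[C@H](O[Si](C)(C)C(C)(C)C)[C@@H](OC(=O)C(C)C)[C@@H]12 | intermediate
19 | CNP0265772.1: (4Z,6R,7S,8S,9R,10R)-9-hydroxy-8-(2-methylpropanoyloxy)-3,10-epoxy-1-oxogermacra-2,4,11(13)-trien-12,6-olide | C=C1C(=O)O[C@@H]2/C=C(/C)C3=CC(=O)[C@](C)(O3)[C@H](O)[C@@H](OC(=O)C(C)C)[C@@H]12 | target

**Step count.** Total: 14 steps. Longest linear sequence: 12 steps (steps 1–3 and 6–14; steps 4 and 5 prepare boronate 9).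

**Steps most likely to fail**

1. Step 10 (key step). Bromide ion or low-valent nickel may open the terminal epoxide at C5 before the carboxyl group exists; the epoxide oxygen would then close the lactone with retention at C6. Hydrodebromination may also compete with CO2 capture. Fallback: setting out again from 13, a redox-neutral palladium-catalysed hydroxycarbonylation (Pd(OAc)2, Xantphos, CO 1 atm, H2O, Et3N, DMF, 60 °C) should give the same epoxy acid 14 with no metal reductant and no Lewis-acidic manganese salts present. Brief treatment with CSA would then close it to 15, where the main route is rejoined. This fallback makes no compound that is not already listed (F0).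

2. Step 6. The intrinsic 1,2-induction of the α-silyloxy aldehyde opposes the catalyst (mismatched double stereodifferentiation), so facial selectivity at C8, and with it the configuration at C7, may erode; the boronate may also add slowly. Fallback: from 7, PBr3 (Et2O, 0 °C) would give (E)-5-bromopent-3-en-1-yne F1. A catalytic asymmetric Nozaki–Hiyama–Kishi allylation of 6 with F1 (CrCl2 10 mol %, chiral bis(oxazolinyl)carbazole ligand, Mn powder, TMSCl, i-Pr2NEt, THF; aq. HCl work-up) uses a γ-selective, anti-selective allylchromium addition whose facial sense is set by the ligand on the metal. It comes back to the route at 10.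

3. Step 13. Ruthenium may load slowly on the hindered allylic vinyl group and on the electron-poor 1,1-disubstituted alkene, so that oligomerisation or alkene isomerisation outruns closure of the strained bridged ring. Fallback (relay ring-closing metathesis): from aldehyde 16, a Wittig reaction with the ylide from (hex-5-en-1-yl)triphenylphosphonium bromide (KN(SiMe3)2, THF, −78 °C) would give the relay triene F2. With the second-generation Hoveyda–Grubbs catalyst the metal loads on the unhindered terminal alkene, expels cyclopentene and is thereby delivered to C5, from where it closes onto the isopropenyl group. The product is 18, where the route is rejoined.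

**Further compounds**

F0 | step 10 | none | none
F1 | step 6 | (E)-5-bromopent-3-en-1-yne | C#C/C=C/CBr
F2 | step 13 | (1S,2R)-2-[(tert-butyldimethylsilyl)oxy]-1-[(2R,3S)-2-[(1Z)-hepta-1,6-dien-1-yl]-4-methylidene-5-oxooxolan-3-yl]-2-[(2R)-2-methyl-3-oxo-5-(prop-1-en-2-yl)-2,3-dihydrofuran-2-yl]ethyl 2-methylpropanoate | C=C(C)C1=CC(=O)[C@](C)(O1)[C@H](O[Si](C)(C)C(C)(C)C)[C@@H](OC(=O)C(C)C)[C@@H]2[C@@H](/C=C\CCCC=C)OC(=O)C2=C
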